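**Assumptions.** Surinone B has no stereocentre and no stereogenic double bond (the exocyclic enol carbon carries two identical ring arms), so it is achiral and no stereocontrol is needed; the SMILES is the exocyclic-enol tautomer of 2-(13-phenyltridecanoyl)cyclohexane-1,3-dione. Salts and enolates of a numbered compound are treated as forms of that compound and carry its number.

## Retrosynthetic overview

1. Phenethylmagnesium chloride (1) + 11-bromoundecanoic acid (2) ⇐ 13-phenyltridecanoic acid (3), cut at C11–C12 (sp3–sp3 coupling).
2. 3 + methyl 5-oxohexanoate (4) ⇐ acyl imidazolide (5) ⇐ linear methyl 5,7-dioxo-19-phenylnonadecanoate (6), cut at C6–C7. This is a chain-extending Claisen acyl transfer: activated starter acid onto a reduced triketide.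
3. 6 ⇐ Surinone B (7), cut at the C1–C6 bond of 6. This is the intramolecular Claisen ring closure of the presumed polyketide pathway, in which the β-diketone carbon attacks the terminal acyl group.
4. Ring order: the phenyl ring is bought. The cyclohexane-1,3-dione ring is the only ring formed and is closed last, in the same flask as the acyl transfer.

## Route

Step 1
Reactants: 1 phenethylmagnesium chloride; 2 11-bromoundecanoic acid
Product: 3 13-phenyltridecanoic acid
Conditions: 1 (2.3 equiv, 1 M in THF) added to 2, Li2CuCl4 (3 mol %), THF, −20 °C → rt; 1 M HCl
Reagents that add atoms: none
Why: Kochi-type copper-catalysed cross-coupling of a primary alkyl Grignard reagent with a primary bromide: the first equivalent of 1 turns 2 into its chloromagnesium carboxylate, which does not add Grignard reagent at this temperature, and the second displaces bromide at C11; no stereocentre is formed.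

Step 2
Reactants: 3 13-phenyltridecanoic acid; 4 methyl 5-oxohexanoate
Product: 7 Surinone B [2-(1-hydroxy-13-phenyltridecylidene)cyclohexane-1,3-dione], via 13-phenyltridecanoyl imidazolide 5 (not isolated), via methyl 5,7-dioxo-19-phenylnonadecanoate 6 (not isolated)
Conditions: 3, CDI (1.1 equiv), THF, rt, 1 h; transferred at −78 °C into 4 (3.3 equiv) pre-enolised with LiN(i-Pr)2 (3.3 equiv), THF, −78 °C, 20 min; −78 → 0 °C; then KOt-Bu (4 equiv), t-BuOH, 60 °C; 1 M HCl
Reagents that add atoms: none
Why: Proposed new method: a one-flask Claisen acyl transfer/Claisen ring closure that copies the presumed polyketide assembly, in which the kinetic methyl-side lithium enolate of 4 is C-acylated by imidazolide 5 (closest known type: β-diketone synthesis from ketone lithium enolates and acyl imidazolides; of the 3.3 equiv of enolate, one is acylated, one is quenched by the imidazole freed on activation and one by the diketone formed), and the diketonate of 6, once switched to its potassium salt, attacks its own methyl ester through the central carbon in a 6-exo-trig closure driven by formation of the much more acidic triketonate (closest known type: Lacey–Dieckmann cyclisation to 3-acyltetramic acids); no stereocentre is formed and the product is achiral.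

## Compound list

1 | phenethylmagnesium chloride (2-phenylethylmagnesium chloride) | Cl[Mg]CCc1ccccc1 | starting material
2 | 11-bromoundecanoic acid | OC(=O)CCCCCCCCCCBr | starting material
3 | 13-phenyltridecanoic acid | OC(=O)CCCCCCCCCCCCc1ccccc1 | intermediate
4 | methyl 5-oxohexanoate | COC(=O)CCCC(C)=O | starting material
5 | 13-phenyltridecanoyl imidazolide [1-(imidazol-1-yl)-13-phenyltridecan-1-one] | O=C(CCCCCCCCCCCCc1ccccc1)n1ccnc1 | intermediate (not isolated)
6 | methyl 5,7-dioxo-19-phenylnonadecanoate | COC(=O)CCCC(=O)CC(=O)CCCCCCCCCCCCc1ccccc1 | intermediate (not isolated)
7 | Surinone B [2-(1-hydroxy-13-phenyltridecylidene)cyclohexane-1,3-dione] | O=C1CCCC(=O)C1=C(O)CCCCCCCCCCCCc1ccccc1 | target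

## Step count and risk

Total step count: 2.
Longest linear sequence: 2 steps (2 → 3 → 7).

The route has only two steps, so both are ranked, and the two bond-forming stages of step 2 are ranked separately.

**1. Step 2, acyl-transfer stage (highest risk).** The kinetic enolate of 4 may close onto its own ester to give cyclohexane-1,3-dione before it meets 5. It may also be O-acylated, or partly equilibrate to the internal enolate. The fallback sets out from 3 and comes back at 6. Treat 3 with MeLi (2.2 equiv, THF, 0 °C, then aqueous NH4Cl) to give 14-phenyltetradecan-2-one F1. Condense this with dimethyl glutarate (5 equiv) and NaH (3 equiv) in THF at reflux. The thermodynamically controlled crossed Claisen at the methyl group gives the sodium salt of 6, which is closed to 7 with KOt-Bu as in step 2. This inverts the polarity of the chain-extending Claisen: the long chain becomes the nucleophile and the C5 unit the electrophile. It also removes the self-cyclising keto ester enolate.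

**2. Step 2, ring-closure stage.** The chelated diketonate of 6 is a weak nucleophile toward an unactivated methyl ester, and alkoxide can cleave the diketone by retro-Claisen. The fallback sets out from 6 and comes back at 7. Isolate 6 by quenching step 2 with aqueous NH4Cl before KOt-Bu is added. Saponify it with LiOH (THF/H2O, rt) to 5,7-dioxo-19-phenylnonadecanoic acid F2. Treat this with DCC (1.2 equiv) and DMAP (1.2 equiv) in CH2Cl2 at rt. The activated carboxyl group acylates the diketone intramolecularly, and any enol lactone formed by O-acylation is carried to the C-acyl triketone by DMAP-mediated O-to-C acyl migration. This replaces enolate attack on an ester by electrophilic activation of the acid.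

**3. Step 1.** The chloromagnesium carboxylate of 2 may be poorly soluble at −20 °C, and homocoupling or β-hydride elimination of the alkylcopper species can lower the yield. The fallback sets out from 2 and comes back at 3. Alkylate lithium phenylacetylide (2.2 equiv, from phenylacetylene and n-BuLi, THF/DMPU, 0 °C → rt; the first equivalent forms the lithium carboxylate of 2) to give 13-phenyltridec-12-ynoic acid F3. Hydrogenate this (H2, 1 atm, Pd/C, EtOAc, rt) to 3. This replaces the copper-catalysed coupling by an acetylide SN2 alkylation and reduction.

In step 2, the excess 4 ends up as water-soluble cyclohexane-1,3-dione and is removed in the aqueous work-up.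

## Further compounds

F1 | step 2 | 14-phenyltetradecan-2-one | CC(=O)CCCCCCCCCCCCc1ccccc1
F2 | step 2 | 5,7-dioxo-19-phenylnonadecanoic acid | OC(=O)CCCC(=O)CC(=O)CCCCCCCCCCCCc1ccccc1
F3 | step 1 | 13-phenyltridec-12-ynoic acid | OC(=O)CCCCCCCCCCC#Cc1ccccc1
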